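**Strategy.** The target, an ent-labd-7-ene, hides (S)-carvone in ring B: the C8 methyl sits on the C7=C8 alkene para to C5, and C5 carries the gem-dimethyl carbon C4, which is carvone's isopropenyl carbon. The plan therefore builds ring A onto ring B by a C3–C4 closure. In one operation, hydrogen-atom transfer to the isopropenyl group and 6-exo addition of the resulting tertiary radical to a tethered aldehyde make the C3–C4 bond, quaternary C4 and the C3 carbinol of a trans-fused bicycle. The precursor is carvone bearing at C10 a methyl group and, trans to the isopropenyl group, a 3-oxopropyl chain. The C9 enone later takes up the side chain by addition and oxidative transposition.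

Key step: step 5

Assumption: methyl hydrogen (R)-3-methylglutarate (12) is purchased as the single enantiomer (the half-ester available by desymmetrising 3-methylglutaric anhydride or its dimethyl ester); bicyclic compounds carry labdane numbering (ring A: C1–C5 and C10; ring B: C5–C10; side chain C11–C15).

**Step 1**
Reactants: 1 (S)-(+)-carvone
Product: 3 (5S,6R)-6-methylcarvone (methyl trans to the isopropenyl group; a C6 epimer converges in step 2), via lithium dienolate 2 (not isolated)
Conditions: LiN(i-Pr)2, THF, −78 °C; then MeI, −78 → 0 °C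
Reagents that add atoms: iodomethane, CI
Why: Kinetic deprotonation at the only sp3 α-carbon gives the cross-conjugated dienolate, and its C-methylation (enolate alkylation) should occur mainly anti to the adjacent isopropenyl group, although this C–H stereocentre is planarised again in step 2.

**Step 2**
Reactants: 3 (5S,6R)-6-methylcarvone; 4 allyl bromide
Product: 6 (5R,6R)-6-allyl-6-methylcarvone (allyl trans and methyl cis to the isopropenyl group), via lithium enolate 5 (not isolated)
Conditions: LiN(i-Pr)2, THF, −78 → 0 °C; then 4, DMPU, −78 °C → rt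
Reagents that add atoms: none
Why: Enolate alkylation: the tetrasubstituted enolate should be attacked by the reactive allylic bromide on the face opposite to the neighbouring isopropenyl group, which sets quaternary C10 with the three-carbon chain trans to the isopropenyl group.

**Step 3**
Reactants: 6 (5R,6R)-6-allyl-6-methylcarvone
Product: 8 (5R,6R)-6-(3-hydroxypropyl)-2,6-dimethyl-5-(prop-1-en-2-yl)cyclohex-2-en-1-one, via alkyldisiamylborane 7 (not isolated)
Conditions: (Sia)2BH (from BH3·THF and 2-methylbut-2-ene), THF, 0 °C; then 30% H2O2, 3 M aq NaOAc, 0 °C → rt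
Reagents that add atoms: hydrogen peroxide, OO
Why: Hydroboration–oxidation: the bulky dialkylborane should add anti-Markovnikov to the monosubstituted allyl alkene far faster than to the hindered 1,1-disubstituted isopropenyl alkene or the deactivated enone carbonyl, and acetate-buffered peroxide oxidises the C–B bond without supplying the hydroperoxide anion needed for nucleophilic epoxidation of the enone.

**Step 4**
Reactants: 8 hydroxypropyl enone
Product: 9 (5R,6R)-2,6-dimethyl-6-(3-oxopropyl)-5-(prop-1-en-2-yl)cyclohex-2-en-1-one (6-methyl-6-(3-oxopropyl)carvone; chain trans to isopropenyl)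
Conditions: Dess–Martin periodinane, NaHCO3, CH2Cl2, 0 °C → rt
Reagents that add atoms: none
Why: Dess–Martin oxidation converts the primary alcohol into the aldehyde under buffered, non-enolising conditions that leave the enone and the isopropenyl group alone.

**Step 5**
Reactants: 9 keto aldehyde
Product: 10 trans-fused 3-hydroxy-4,4,8,10-tetramethyl-Δ7-octalin-9-one (3-OH equatorial and cis to the C10 methyl; H5 trans to the C10 methyl)
Conditions: Fe(acac)3 (30 mol %), PhSiH3 (2.5 equiv), degassed EtOH, 60 °C
Reagents that add atoms: none
Why: The trivalent iron hydride formed from Fe(acac)3, PhSiH3 and ethanol transfers a hydrogen atom to the terminal CH2 of the isopropenyl group (Markovnikov MHAT), the nucleophilic tertiary C4 radical adds to the carbon of the tethered aldehyde, and the alkoxy radical is reduced by divalent iron and protonated by ethanol, which returns the iron to the cycle. The closest known reaction type is the iron-hydride reductive radical cyclisation of alkene-tethered ketones, together with iron-hydride additions of unactivated alkenes to aldehydes. Ring A closes in the 6-exo-trig mode on the C=O group through a chair in which the C5–C4 and C10–C1 bonds are both equatorial on ring B. The trans ring fusion is not at stake because C5 comes from carvone and C10 was fixed in step 2; the only new stereocentre, C3, should be set by the chair-like transition state with the aldehyde oxygen pseudo-equatorial, and its epimer would be carried equally well because C3 becomes a ketone in step 16. The selectivity needed is hydrogen-atom transfer to the electron-rich 1,1-disubstituted alkene rather than to the electron-poor trisubstituted enone alkene, which the polarity and substitution of the two alkenes secure; the enone cannot compete as an acceptor because attack on C7 or C9 would close a four-membered ring.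

**Step 6**
Reactants: 10 bicyclic hydroxy enone
Product: 11 3-(triethylsilyloxy)-4,4,8,10-tetramethyl-Δ7-octalin-9-one (configuration as in 10)
Conditions: Et3SiOTf, 2,6-lutidine, CH2Cl2, −78 → 0 °C
Reagents that add atoms: triethylsilyl trifluoromethanesulfonate, CC[Si](CC)(CC)OS(=O)(=O)C(F)(F)F
Why: Silyl triflate/hindered base silylation masks the neopentyl-type C3 hydroxyl as an acid-labile triethylsilyl ether, so that it consumes no organolithium in step 11 and is not oxidised in step 12.

**Step 7**
Reactants: 12 methyl hydrogen (R)-3-methylglutarate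
Product: 13 methyl (R)-5-hydroxy-3-methylpentanoate
Conditions: BH3·SMe2, THF, −10 °C → rt; MeOH quench
Reagents that add atoms: none
Why: Chemoselective borane reduction of the carboxylic acid (through the acyloxyborane) in the presence of the methyl ester leaves the stereocentre untouched; the crude hydroxy ester is silylated at once to forestall lactonisation.

**Step 8**
Reactants: 13 hydroxy ester
Product: 14 methyl (R)-3-methyl-5-(triisopropylsilyloxy)pentanoate
Conditions: i-Pr3SiCl, imidazole, DMF, rt
Reagents that add atoms: triisopropylsilyl chloride, CC(C)[Si](Cl)(C(C)C)C(C)C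
Why: Imidazole-mediated silylation of the primary alcohol installs a triisopropylsilyl ether that survives hydride, organolithium, chlorochromate, dissolving metal and mild acid.

**Step 9**
Reactants: 14 silyloxy ester
Product: 15 (S)-3-methyl-5-(triisopropylsilyloxy)pentan-1-ol
Conditions: LiAlH4, Et2O, 0 °C
Reagents that add atoms: none
Why: Ester reduction with LiAlH4 gives the primary alcohol and touches neither the silyl ether nor the remote stereocentre.

**Step 10**
Reactants: 15 silyloxy alcohol
Product: 16 (R)-(5-iodo-3-methylpentyloxy)triisopropylsilane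
Conditions: I2, PPh3, imidazole, CH2Cl2, 0 °C → rt
Reagents that add atoms: iodine, II
Why: Appel-type iodination converts the primary alcohol into the iodide by SN2 displacement without affecting the stereocentre two carbons away.

**Step 11**
Reactants: 16 side-chain iodide; 11 silyl-protected bicyclic enone
Product: 18 (13S)-9-hydroxy-3-(triethylsilyloxy)-15-(triisopropylsilyloxy)labd-7-ene (C9 carbinol configuration inconsequential), via alkyllithium 17 (not isolated)
Conditions: 16, t-BuLi (2.1 equiv), Et2O/pentane, −78 °C; then 11, Et2O, −78 → 0 °C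
Reagents that add atoms: none
Why: Iodine–lithium exchange with two equivalents of t-BuLi gives the primary alkyllithium, which should add 1,2 to the enone carbonyl (carbonyl addition; C10 bears no α-hydrogen to enolise), mainly anti to the axial C10 methyl, and the configuration of the new C9 carbinol does not matter because C9 becomes sp2 in step 12.

**Step 12**
Reactants: 18 tertiary allylic alcohol
Product: 19 (13S)-3-(triethylsilyloxy)-15-(triisopropylsilyloxy)labd-8-en-7-one
Conditions: pyridinium chlorochromate [C5H5NH][CrO3Cl], 4 Å molecular sieves, CH2Cl2, rt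
Reagents that add atoms: pyridinium chlorochromate, [O-][Cr](=O)(=O)Cl.c1cc[nH+]cc1
Why: Oxidative 1,3-transposition of a tertiary allylic alcohol (Dauben-type: chromate ester, [3,3]-shift of the chromate to C7, oxidation by the hexavalent chromium) should deliver the tetrasubstituted 8-en-7-one, a sequence that is routine for carbinols derived from 6,6-dialkylcarvones.

**Step 13**
Reactants: 19 transposed enone
Product: 21 (13S)-3-(triethylsilyloxy)-15-(triisopropylsilyloxy)labd-7-en-7-yl trifluoromethanesulfonate (H9 trans to the C10 methyl), via lithium enolate 20 (not isolated)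
Conditions: Li (2.2 equiv), t-BuOH (1.0 equiv), NH3/THF, −78 °C; NH3 evaporated; then PhNTf2, THF, −78 °C → rt
Reagents that add atoms: N-phenylbis(trifluoromethanesulfonimide), O=S(=O)(N(c1ccccc1)S(=O)(=O)C(F)(F)F)C(F)(F)F
Why: Dissolving-metal reduction of the enone forms the C7(O)=C8 lithium enolate regiospecifically after protonation of the β-carbon C9 by t-BuOH along the axial trajectory anti to the C10 methyl (side chain equatorial, the labdane C9 configuration), and O-sulfonylation with the triflimide (regiospecific enolate trapping) locks that regiochemistry in the enol triflate.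

**Step 14**
Reactants: 21 enol triflate
Product: 22 (13S)-3-(triethylsilyloxy)-15-(triisopropylsilyloxy)labd-7-ene
Conditions: Pd(OAc)2 (cat.), PPh3, HCO2H, Et3N, DMF, 60 °C
Reagents that add atoms: none
Why: Palladium-catalysed formate reduction of the enol triflate (oxidative addition to zerovalent palladium, formate decarboxylation to the palladium hydride, reductive elimination) replaces the triflate by hydrogen without moving the C7=C8 double bond or touching the silyl ethers.

**Step 15**
Reactants: 22 bis-silyl ether
Product: 23 (13S)-15-(triisopropylsilyloxy)labd-7-en-3-ol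
Conditions: PPTS (cat.), MeOH/CH2Cl2, rt
Reagents that add atoms: none
Why: Acid-catalysed methanolysis should cleave the triethylsilyl ether selectively because it is several orders of magnitude more acid-labile than the primary triisopropylsilyl ether.

**Step 16**
Reactants: 23 C3 alcohol
Product: 24 (13S)-15-(triisopropylsilyloxy)labd-7-en-3-one
Conditions: Dess–Martin periodinane, NaHCO3, CH2Cl2, rt
Reagents that add atoms: none
Why: Dess–Martin oxidation of the hindered secondary alcohol gives the C3 ketone without affecting the trisubstituted alkene or the silyl ether.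

**Step 17**
Reactants: 24 C3 ketone
Product: 26 (13S)-2-hydroxy-15-(triisopropylsilyloxy)labd-7-en-3-one (2-OH equatorial; trans to the C10 methyl), via potassium enolate 25 (not isolated)
Conditions: KN(SiMe3)2, THF, −78 °C; then 3-phenyl-2-(phenylsulfonyl)oxaziridine, −78 °C; AcOH quench
Reagents that add atoms: 3-phenyl-2-(phenylsulfonyl)oxaziridine, O=S(=O)(N1OC1c1ccccc1)c1ccccc1
Why: Enolate hydroxylation with an N-sulfonyloxaziridine: the ketone can enolise only towards C2 because C4 is quaternary, and the oxidant should approach the enolate from the face opposite to the syn-axial C4 and C10 methyl groups, which places the new C2 hydroxyl equatorial (also the more stable epimer).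

**Step 18**
Reactants: 26 α-hydroxy ketone
Product: 27 (13S)-2,15-dihydroxylabd-7-en-3-one
Conditions: HF·pyridine, pyridine, THF, 0 °C → rt
Reagents that add atoms: none
Why: Fluoride-mediated desilylation under pyridine buffering removes the primary triisopropylsilyl ether under conditions too mild to isomerise the α-ketol or the alkene.

**Step 19**
Reactants: 27 dihydroxy ketone
Product: 28 (13S)-3-oxolabd-7-ene-2,15-diyl diacetate
Conditions: Ac2O, pyridine, DMAP (cat.), CH2Cl2, 0 °C → rt
Reagents that add atoms: acetic anhydride, CC(=O)OC(C)=O
Why: DMAP-catalysed acetylation esterifies the primary C15 and the secondary C2 hydroxyl in one operation, and the C3 oxygen cannot compete because it is still a ketone.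

**Step 20**
Reactants: 28 diacetoxy ketone
Product: 29 (2S,3S,5S,9R,10S,13S)-3-hydroxylabd-7-ene-2,15-diyl diacetate (CNP0144124.2)
Conditions: NaBH4, MeOH/THF, −40 °C; AcOH quench
Reagents that add atoms: none
Why: Borohydride reduction: hydride should attack the C3 ketone axially from the face opposite to the syn-axial C4 and C10 methyl groups, giving the equatorial C3 alcohol trans to the C2 acetate, while low temperature and an acidic quench guard against acetyl migration.

**Compound list**
1 | (S)-(+)-carvone | CC1=CC[C@@H](CC1=O)C(C)=C | starting material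
2 | lithium dienolate of 1 | CC1=CC[C@@H](C=C1O[Li])C(C)=C | intermediate
3 | (5S,6R)-2,6-dimethyl-5-(prop-1-en-2-yl)cyclohex-2-en-1-one (trans-6-methylcarvone) | CC1=CC[C@H](C(C)=C)[C@@H](C)C1=O | intermediate
4 | allyl bromide | C=CCBr | starting material
5 | lithium enolate of 3 | CC1=CC[C@H](C(C)=C)C(C)=C1O[Li] | intermediate
6 | (5R,6R)-6-allyl-2,6-dimethyl-5-(prop-1-en-2-yl)cyclohex-2-en-1-one | O=C1C(C)=CC[C@H](C(C)=C)[C@@]1(C)CC=C | intermediate
7 | bis(3-methylbutan-2-yl)borane adduct of 6 at the terminal allyl carbon | O=C1C(C)=CC[C@H](C(C)=C)[C@@]1(C)CCCB(C(C)C(C)C)C(C)C(C)C | intermediate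
8 | (5R,6R)-6-(3-hydroxypropyl)-2,6-dimethyl-5-(prop-1-en-2-yl)cyclohex-2-en-1-one | O=C1C(C)=CC[C@H](C(C)=C)[C@@]1(C)CCCO | intermediate
9 | (5R,6R)-2,6-dimethyl-6-(3-oxopropyl)-5-(prop-1-en-2-yl)cyclohex-2-en-1-one | O=C1C(C)=CC[C@H](C(C)=C)[C@@]1(C)CCC=O | intermediate
10 | trans-fused 3-hydroxy-4,4,8,10-tetramethyl-Δ7-octalin-9-one (3-OH equatorial) | O=C1C(C)=CC[C@@H]2C(C)(C)[C@H](O)CC[C@@]12C | intermediate
11 | 3-O-triethylsilyl ether of 10 | O=C1C(C)=CC[C@@H]2C(C)(C)[C@H](O[Si](CC)(CC)CC)CC[C@@]12C | intermediate
12 | methyl hydrogen (R)-3-methylglutarate | OC(=O)C[C@@H](C)CC(=O)OC | starting material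
13 | methyl (R)-5-hydroxy-3-methylpentanoate | OCC[C@@H](C)CC(=O)OC | intermediate
14 | methyl (R)-3-methyl-5-(triisopropylsilyloxy)pentanoate | CC(C)[Si](C(C)C)(C(C)C)OCC[C@@H](C)CC(=O)OC | intermediate
15 | (S)-3-methyl-5-(triisopropylsilyloxy)pentan-1-ol | CC(C)[Si](C(C)C)(C(C)C)OCC[C@@H](C)CCO | intermediate
16 | (R)-(5-iodo-3-methylpentyloxy)triisopropylsilane | CC(C)[Si](C(C)C)(C(C)C)OCC[C@@H](C)CCI | intermediate
17 | (S)-[3-methyl-5-(triisopropylsilyloxy)pentyl]lithium | CC(C)[Si](C(C)C)(C(C)C)OCC[C@@H](C)CC[Li] | intermediate
18 | (13S)-9-hydroxy-3-(triethylsilyloxy)-15-(triisopropylsilyloxy)labd-7-ene (side chain at C9 anti to the C10 methyl assumed) | O[C@]1(CC[C@H](C)CCO[Si](C(C)C)(C(C)C)C(C)C)C(C)=CC[C@@H]2C(C)(C)[C@H](O[Si](CC)(CC)CC)CC[C@@]12C | intermediate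
19 | (13S)-3-(triethylsilyloxy)-15-(triisopropylsilyloxy)labd-8-en-7-one | O=C1C[C@@H]2C(C)(C)[C@H](O[Si](CC)(CC)CC)CC[C@@]2(C)C(CC[C@H](C)CCO[Si](C(C)C)(C(C)C)C(C)C)=C1C | intermediate
20 | lithium C7 enolate of the 9-H ketone (C7=C8; H9 trans to C10 methyl) | CC(C)[Si](C(C)C)(C(C)C)OCC[C@@H](C)CC[C@@H]1C(C)=C(O[Li])C[C@@H]2C(C)(C)[C@H](O[Si](CC)(CC)CC)CC[C@@]12C | intermediate
21 | (13S)-3-(triethylsilyloxy)-15-(triisopropylsilyloxy)labd-7-en-7-yl trifluoromethanesulfonate | CC(C)[Si](C(C)C)(C(C)C)OCC[C@@H](C)CC[C@@H]1C(C)=C(OS(=O)(=O)C(F)(F)F)C[C@@H]2C(C)(C)[C@H](O[Si](CC)(CC)CC)CC[C@@]12C | intermediate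
22 | (13S)-3-(triethylsilyloxy)-15-(triisopropylsilyloxy)labd-7-ene | CC(C)[Si](C(C)C)(C(C)C)OCC[C@@H](C)CC[C@@H]1C(C)=CC[C@@H]2C(C)(C)[C@H](O[Si](CC)(CC)CC)CC[C@@]12C | intermediate
23 | (13S)-15-(triisopropylsilyloxy)labd-7-en-3-ol | CC(C)[Si](C(C)C)(C(C)C)OCC[C@@H](C)CC[C@@H]1C(C)=CC[C@@H]2C(C)(C)[C@H](O)CC[C@@]12C | intermediate
24 | (13S)-15-(triisopropylsilyloxy)labd-7-en-3-one | CC(C)[Si](C(C)C)(C(C)C)OCC[C@@H](C)CC[C@@H]1C(C)=CC[C@@H]2C(C)(C)C(=O)CC[C@@]12C | intermediate
25 | potassium C2=C3 enolate of 24 | CC(C)[Si](C(C)C)(C(C)C)OCC[C@@H](C)CC[C@@H]1C(C)=CC[C@@H]2C(C)(C)C(O[K])=CC[C@@]12C | intermediate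
26 | (13S)-2-hydroxy-15-(triisopropylsilyloxy)labd-7-en-3-one (2-OH equatorial) | CC(C)[Si](C(C)C)(C(C)C)OCC[C@@H](C)CC[C@@H]1C(C)=CC[C@@H]2C(C)(C)C(=O)[C@@H](O)C[C@@]12C | intermediate
27 | (13S)-2,15-dihydroxylabd-7-en-3-one | OCC[C@@H](C)CC[C@@H]1C(C)=CC[C@@H]2C(C)(C)C(=O)[C@@H](O)C[C@@]12C | intermediate
28 | (13S)-3-oxolabd-7-ene-2,15-diyl diacetate | CC(=O)OCC[C@@H](C)CC[C@@H]1C(C)=CC[C@@H]2C(C)(C)C(=O)[C@@H](OC(C)=O)C[C@@]12C | intermediate
29 | (2S,3S,5S,9R,10S,13S)-3-hydroxylabd-7-ene-2,15-diyl diacetate (CNP0144124.2) | CC(=O)OCC[C@@H](C)CC[C@@H]1C(C)=CC[C@@H]2C(C)(C)[C@H](O)[C@@H](OC(C)=O)C[C@@]12C | target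

**Step count.** Total: 20 steps. Longest linear sequence: 16 steps (steps 1–6 and 11–20); the side-chain iodide takes 4 steps (7–10).

**Steps most likely to fail**

Step 5. The tertiary radical may be reduced before it cyclises, the aldehyde may be hydrosilylated, or the alkoxy radical may reopen the ring before it is reduced. Fallback: setting out from 9, Markovnikov hydrobromination of the isopropenyl group (HBr in AcOH, CH2Cl2, 0 °C) would give the tertiary bromide F1. Slow addition of Bu3SnH with AIBN in benzene at 80 °C then generates the same C4 radical by bromine abstraction and closes ring A on the formyl group. This 6-exo cyclisation onto an aldehyde is established tin-hydride chemistry, and the stannane traps the alkoxy radical quickly. The route is rejoined at 10.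

Step 13. Proton transfer may move the enolate towards C6 before it is trapped, or O-sulfonylation may stay incomplete in a medium that still holds lithium alkoxide and amide. Fallback: setting out from 19, the enolate 20 is generated in the same way but quenched with the harder and faster electrophile ClP(O)(OEt)2, which would give the enol diethyl phosphate F2. Reductive C–O cleavage with Li in EtNH2/t-BuOH/THF at 0 °C then leads directly to alkene 22, so that neither the triflate 21 nor the palladium step is needed. The route is rejoined at 22.

Step 3. The borane may also attack the isopropenyl group or reduce the ketone, and the peroxide work-up may epoxidise the enone. Fallback: setting out from 6, the allyl group is oxidised directly to the aldehyde by the nitrite-modified, aldehyde-selective Wacker oxidation (PdCl2(PhCN)2, CuCl2, AgNO2, O2, t-BuOH/MeNO2, rt). This uses neither a boron hydride nor peroxide and skips 7 and 8. The route is rejoined at 9, and the fallback makes no compound outside the list (F0).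

**Further compounds**
F1 | step 5 | 5-(2-bromopropan-2-yl)-2,6-dimethyl-6-(3-oxopropyl)cyclohex-2-en-1-one (configuration as in 9) | O=C1C(C)=CC[C@H](C(C)(C)Br)[C@@]1(C)CCC=O
F2 | step 13 | diethyl (13S)-3-(triethylsilyloxy)-15-(triisopropylsilyloxy)labd-7-en-7-yl phosphate | CC(C)[Si](C(C)C)(C(C)C)OCC[C@@H](C)CC[C@@H]1C(C)=C(OP(=O)(OCC)OCC)C[C@@H]2C(C)(C)[C@H](O[Si](CC)(CC)CC)CC[C@@]12C
F0 | step 3 | none | none
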